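A direct plan would keep ring B as 2,4-dibromophenol A1 and grow ring A from cyclopent-2-en-1-one A2:
epoxidation to the epoxy ketone A3, phenoxide opening to the 2-aryloxy enone A4, ketalisation to the dimethyl ketal A5, carbene ring
expansion to the bromodiene ketal A6, aromatisation to the monobromo phenol A7, closing dibromination.
Weakest would be the epoxidation: it would set two stereocentres only for the next step to erase them;
the ketalisation: it would mask a carbonyl only to serve the carbene step and be undone two steps later;
and the carbene addition, cyclopropane opening and dehydrobromination: a three-stage cascade without close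
precedent on a hindered, electron-poor enol ether, which would stake ring A on one ionisation mode of
material that already carries ring B and would place only one bromine of five.

Ring A: C1–OH, C2–OAr, Br on C3/C4/C6; ring B: C1'–O, Br on C2'/C4'.
Cuts: C4–Br (only open position ortho/para to OH), then ring B itself at C1'–C2' and C5'–C6'.
C2'–C5' are C3–C6 of 3,5-dibromo-2H-pyran-2-one; C1'/C6' are the two alkene carbons of the ketene acetal of 3,6-dibromocatechol.
Ring A is bought, ring B arises last on ring A's oxygen; no aryl–O–aryl coupling.
Enabling feature: Br on C2'/C4' beside C1' is the pyrone pattern; the free C1–OH lets both catechol oxygens sit on C1', and Br on C3/C6 makes them equivalent.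
No step only sets or erases a stereocentre or masks a carbonyl; no carbene.

Key step: step 3

Assumption: 3,6-dibromocatechol 1 and 3,5-dibromo-2H-pyran-2-one 5 are taken to be purchasable; the target has no stereocentre and the one chiral intermediate 6 is racemic and not isolated.

**Step 1**
Reactants: 1 3,6-dibromobenzene-1,2-diol (3,6-dibromocatechol), 2 triethyl orthoacetate
Product: 3 4,7-dibromo-2-ethoxy-2-methyl-1,3-benzodioxole
Conditions: MeC(OEt)3 (3 equiv), PPTS (2 mol %), PhMe, 110 °C, EtOH distilled off
Reagents that add atoms: triethyl orthoacetate, CC(OCC)(OCC)OCC
Why: Acid-catalysed ortho ester exchange by the two adjacent phenols (cyclic ortho ester formation), driven by removal of ethanol and by closure of the five-membered dioxole ring; the symmetric catechol gives a product without a stereocentre.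

**Step 2**
Reactants: 3 4,7-dibromo-2-ethoxy-2-methyl-1,3-benzodioxole
Product: 4 4,7-dibromo-2-methylidene-1,3-benzodioxole
Conditions: Me3SiOTf (1.1 equiv), iPr2NEt (1.3 equiv), CH2Cl2, −20 → 20 °C; pentane, filtration through basic Al2O3; used at once
Reagents that add atoms: none
Why: Silyl triflate/amine elimination of an ortho ester to a ketene acetal (the standard acetal-to-enol-ether reaction), in which the silyl group takes the more basic ethoxy oxygen and the hindered amine deprotonates the methyl group of the resulting 2-methyl-1,3-benzodioxolium ion, leaving the aryl bromides and aryl C–O bonds untouched.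

**Step 3**
Reactants: 4 4,7-dibromo-2-methylidene-1,3-benzodioxole, 5 3,5-dibromo-2H-pyran-2-one
Product: 8 3,6-dibromo-2-(2,4-dibromophenoxy)phenol, via bicyclic spiro lactone 6 (not isolated), via spiro cyclohexadiene 7 (not isolated)
Conditions: 4 (1.3 equiv), o-xylene, 4 Å MS, 100 → 140 °C; then TsOH·H2O (5 mol %), MeOH–THF, 25 °C
Reagents that add atoms: none
Why: The electron-rich exocyclic alkene of 4 adds to the electron-poor diene C3–C6 of 5 in an inverse-electron-demand Diels–Alder reaction, the nucleophilic CH2 bonding to C6 (the dienyl-ester terminus beside the ring oxygen) and the acetal carbon to the bromine-bearing C3, to give lactone 6; cycloreversion expels CO2 to give spiro diene 7, and acid then ionises one acetal C–O bond to an O-aryl arenium ion that loses the C6' proton, so that ring B becomes aromatic and the departing oxygen becomes the free C1–OH of 8. The closest known reaction type is the benzannulation of 2-pyrones with ketene acetals (cycloaddition, loss of CO2, loss of an alcohol), here with the alcohol tethered, together with the regioselective cycloadditions of 3,5-dibromo-2-pyrone with donor alkenes, which bond the donor-bearing carbon to C3. Ring B is closed by intermolecular [4+2] cycloaddition, which forms C1'–C2' and C5'–C6', and is aromatised by cycloreversion and β-elimination. The two bridgehead stereocentres of racemic 6 disappear with the CO2, the spiro carbon is not a stereocentre, and 8 is achiral. The selectivities needed are the orientation of the cycloaddition, secured by the matched polarisation of the two partners, and an acetal opening without regiochemical choice, secured by the twofold symmetry of the 3,6-dibromocatechol unit, whose two C–O bonds lead to the same product. Should the acetal of 6 open before CO2 is lost, the bicyclo[2.2.2]octadiene lactone so formed would extrude CO2 to the same 8.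

**Step 4**
Reactants: 8 3,6-dibromo-2-(2,4-dibromophenoxy)phenol
Product: 9 3,4,6-tribromo-2-(2,4-dibromophenoxy)phenol (target)
Conditions: Br2 (1.05 equiv), AcOH, 20 °C
Reagents that add atoms: bromine, BrBr
Why: Electrophilic aromatic bromination directed by the free hydroxyl, whose ortho positions C2 and C6 are occupied so that C4 is its only open ortho/para site, while C5 is meta to it and ring B is deactivated by two bromines, so one equivalent should stop at the target.

**Compound list**

1 | 3,6-dibromobenzene-1,2-diol (3,6-dibromocatechol) | Oc1c(Br)ccc(Br)c1O | starting material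
2 | triethyl orthoacetate (1,1,1-triethoxyethane) | CC(OCC)(OCC)OCC | starting material
3 | 4,7-dibromo-2-ethoxy-2-methyl-1,3-benzodioxole | CCOC1(C)Oc2c(Br)ccc(Br)c2O1 | intermediate
4 | 4,7-dibromo-2-methylidene-1,3-benzodioxole | C=C1Oc2c(Br)ccc(Br)c2O1 | intermediate
5 | 3,5-dibromo-2H-pyran-2-one | O=C1OC=C(Br)C=C1Br | starting material
6 | 4,4',7,7'-tetrabromospiro[1,3-benzodioxole-2,5'-[2]oxabicyclo[2.2.2]oct[7]en]-3'-one (racemic, one enantiomer drawn; Br on the bridgehead beside the carbonyl and on the alkene carbon beside the O-bearing bridgehead; not isolated) | O=C1O[C@H]2CC3(Oc4c(Br)ccc(Br)c4O3)[C@]1(Br)C=C2Br | intermediate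
7 | 2',4,4',7-tetrabromospiro[1,3-benzodioxole-2,1'-cyclohexa[2,4]diene] (achiral, not isolated) | BrC1=CC(Br)=CCC12Oc3c(Br)ccc(Br)c3O2 | intermediate
8 | 3,6-dibromo-2-(2,4-dibromophenoxy)phenol | Oc1c(Br)ccc(Br)c1Oc1ccc(Br)cc1Br | intermediate
9 | 3,4,6-tribromo-2-(2,4-dibromophenoxy)phenol | Oc1c(Br)cc(Br)c(Br)c1Oc1ccc(Br)cc1Br | target

Total steps: 4. Longest linear sequence: 4 (1 → 3 → 4 → 8 → 9).

Steps most likely to fail, riskiest first:

Step 3. The cycloaddition could be outrun by acid-induced oligomerisation of the ketene acetal or by its capture by the phenol as it forms, or the adduct could resist loss of CO2. The fallback sets out from 1 and joins the two arenes directly. Mono-O-arylation of 1 with bis(2,4-dibromophenyl)iodonium chloride F1, prepared from 1,3-dibromobenzene with (IO)2SO4 in H2SO4 and then NaCl, using K2CO3 (1 equiv) in DMF at 60 °C, would transfer one 2,4-dibromophenyl group to either of the two equivalent oxygens. This would give 8, where the route is rejoined.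

Step 2. Silylation at a ring oxygen could open the dioxole, and the ketene acetal could hydrolyse or oligomerise during isolation. The fallback sets out from 1. Acid-catalysed acetal exchange with (phenylselanyl)acetaldehyde diethyl acetal would give 4,7-dibromo-2-[(phenylselanyl)methyl]-1,3-benzodioxole F2. Oxidation with NaIO4 (NaHCO3, aqueous MeOH) would give 4,7-dibromo-2-[(benzeneseleninyl)methyl]-1,3-benzodioxole F3. Its selenoxide syn-elimination on warming in toluene with iPr2NH can take only the acetal hydrogen and would release 4 in the presence of 5, so the route is rejoined at 4.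

Step 1. The exchange could stop at open-chain mixed ortho esters, or the cyclic ortho ester could hydrolyse to the catechol monoacetate on isolation. The fallback sets out from 1 and replaces the equilibrium exchange by an irreversible addition. One phenol would add under acid catalysis across the double bond of 1,1-diethoxyethene, and the second would displace ethanol intramolecularly to give 3, where the route is rejoined. No new compound would arise on this way: F0.

**Further compounds**

F1 | step 3 | bis(2,4-dibromophenyl)iodonium chloride | [Cl-].Brc1ccc([I+]c2ccc(Br)cc2Br)c(Br)c1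
F2 | step 2 | 4,7-dibromo-2-[(phenylselanyl)methyl]-1,3-benzodioxole | Brc1ccc(Br)c2OC(C[Se]c3ccccc3)Oc12
F3 | step 2 | 4,7-dibromo-2-[(benzeneseleninyl)methyl]-1,3-benzodioxole (racemic at selenium) | Brc1ccc(Br)c2OC(C[Se](=O)c3ccccc3)Oc12
F0 | step 1 | none | none
A1 | direct plan | 2,4-dibromophenol | Oc1ccc(Br)cc1Br
A2 | direct plan | cyclopent-2-en-1-one | O=C1C=CCC1
A3 | direct plan | 6-oxabicyclo[3.1.0]hexan-2-one (racemic, cis-fused) | O=C1CC[C@H]2O[C@@H]12
A4 | direct plan | 2-(2,4-dibromophenoxy)cyclopent-2-en-1-one | O=C1CCC=C1Oc1ccc(Br)cc1Br
A5 | direct plan | 2,4-dibromo-1-[(5,5-dimethoxycyclopent-1-en-1-yl)oxy]benzene | COC1(OC)CCC=C1Oc1ccc(Br)cc1Br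
A6 | direct plan | 2,4-dibromo-1-[(2-bromo-6,6-dimethoxycyclohexa-1,3-dien-1-yl)oxy]benzene | COC1(OC)CC=CC(Br)=C1Oc1ccc(Br)cc1Br
A7 | direct plan | 3-bromo-2-(2,4-dibromophenoxy)phenol | Oc1cccc(Br)c1Oc1ccc(Br)cc1Br
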